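**Plan**

Labels: ring A (cyclopentane) = C1 (CH carrying the side chain), C2, C3 (CH2), C4 (quaternary C-CH3), C10 (quaternary C-O). Ring B (cycloheptane) = C4, C5 (CH2), C6 (CHOH), C7 (C(CH3)-O), C8, C9 (CH2), C10. Ring C = the tetrahydrofuran O-C7-C8-C9-C10 made by the ether bridge. Side chain = C11 (CH-CH3) and C12 (CH2O).
Retrosynthesis: cut the vanillate ester bond at the C12 oxygen, take C12-O and C11-H back to an isopropenyl group, and open C7-O (with C6-OH) back to a C6=C7 olefin and a C10 hydroxyl. Then cut C1-C10, C1=C11, C3-C4, and last C6=C7 and C8-C9.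
Enabling feature: in ring A the oxygen-bearing C10 is the direct neighbour of C1, and C1 carries the three-carbon unit C11(CH3)(C12). The array O-C10-C1-C11 is therefore a masked 2-isopropenylcyclopentanol, the product pattern of an ene reaction between a ring B ketone at C10 and a C1=C11 isopropylidene olefin held on C4 by C3-C2.
Forward order: ring B by ring-closing metathesis, side chain built on C4, ring A by the carbonyl-ene reaction, ring C by epoxidation and transannular opening, then C12 oxygenation, C11 reduction and esterification.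
Stereochemistry: C4 comes from the Pd/(S)-t-Bu-PHOX allylation, and C10 and C1 are relayed from C4 in the ene step. C6 and C7 come from epoxidation anti to the C10 hydroxyl with inversion at C7, and C11 from Ru(OAc)2[(S)-BINAP].

Key step: step 9

Remark: ethyl 2-acetylpent-4-enoate, 4-(benzyloxy)-3-methoxybenzoic acid (the O-benzyl form of vanillic acid), (S)-t-Bu-PHOX and Ru(OAc)2[(S)-BINAP] are taken as purchasable.

**Route**

Step 1
Reactants: 1 ethyl 2-acetylpent-4-enoate (ethyl 2-allylacetoacetate; racemic); 2 3-chloro-2-methylprop-1-ene (methallyl chloride)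
Product: 4 ethyl 6-methyl-3-oxo-2-(prop-2-en-1-yl)hept-6-enoate (racemic), via dilithium dianion 3 (not isolated)
Conditions: LiN(i-Pr)2 (2.2 equiv), THF, 0 °C; 2 (1.1 equiv), 0 °C to rt; then 1 M HCl
Reagents that add atoms: none
Why: γ-Alkylation of a β-keto ester dianion, in which the terminal CH2 of 3 is the more basic and less hindered of the two carbanionic sites and takes the allylic chloride, forming C8-C9 and bringing in C7 with its methyl group.

Step 2
Reactants: 4 ethyl 6-methyl-3-oxo-2-(prop-2-en-1-yl)hept-6-enoate
Product: 5 ethyl 4-methyl-7-oxocyclohept-3-ene-1-carboxylate (racemic, enolisable)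
Conditions: second-generation Grubbs catalyst RuCl2(=CHPh)(PCy3)(SIMes) (3 mol %), CH2Cl2 (0.005 M), reflux
Reagents that add atoms: none
Why: Ring-closing olefin metathesis, in which the catalyst loads on the monosubstituted allyl olefin and closes onto the 1,1-disubstituted olefin at high dilution, giving ring B with a necessarily Z C6=C7 bond whose position relative to the ester is fixed by the chain and not by a migratory preference.

Step 3
Reactants: 5 ethyl 4-methyl-7-oxocyclohept-3-ene-1-carboxylate; 6 prop-2-en-1-ol (allyl alcohol)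
Product: 7 prop-2-en-1-yl 4-methyl-7-oxocyclohept-3-ene-1-carboxylate
Conditions: 6 (10 equiv), DMAP (0.3 equiv), 4 Å molecular sieves, toluene, reflux
Reagents that add atoms: none
Why: DMAP-catalysed transesterification of an enolisable β-keto ester, pulled over by excess 6 and by trapping of ethanol, and placed after the metathesis so that no O-allyl olefin can interfere in step 2.

Step 4
Reactants: 7 prop-2-en-1-yl 4-methyl-7-oxocyclohept-3-ene-1-carboxylate
Product: 8 prop-2-en-1-yl 1,4-dimethyl-7-oxocyclohept-3-ene-1-carboxylate (racemic)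
Conditions: MeI (2 equiv), K2CO3 (2 equiv), acetone, 50 °C
Reagents that add atoms: iodomethane, CI
Why: C-Alkylation of a cyclic β-keto ester enolate under mild carbonate conditions, where the racemic quaternary C4 is acceptable because the next step destroys and rebuilds this centre.

Step 5
Reactants: 8 prop-2-en-1-yl 1,4-dimethyl-7-oxocyclohept-3-ene-1-carboxylate
Product: 9 (2R)-2,5-dimethyl-2-(prop-2-en-1-yl)cyclohept-4-en-1-one
Conditions: Pd2(dba)3 (2.5 mol %), (S)-t-Bu-PHOX [(S)-4-tert-butyl-2-(2-diphenylphosphinophenyl)-4,5-dihydrooxazole] (6.25 mol %), toluene, 30 °C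
Reagents that add atoms: none
Why: Decarboxylative asymmetric allylic alkylation (enantioselective Tsuji allylation), in which zerovalent palladium ionises the allyl ester, loss of CO2 leaves an achiral and regiodefined C4=C10 enolate that is allylated inside the chiral P,N-ligand sphere, and the (S)-ligand, which turns allyl 1-methyl-2-oxocycloalkanecarboxylates into (S)-2-allyl-2-methylcycloalkanones, should give the same spatial arrangement here, called R only because C5 now outranks the allyl carbon C3.

Step 6
Reactants: 9 (2R)-2,5-dimethyl-2-(prop-2-en-1-yl)cyclohept-4-en-1-one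
Product: 11 (2R)-2-(3-hydroxypropyl)-2,5-dimethylcyclohept-4-en-1-one, via B-alkyl-9-BBN adduct 10 (not isolated)
Conditions: 9-borabicyclo[3.3.1]nonane (9-BBN, 1.1 equiv), THF, 0 °C to rt; then NaOH, H2O2, 0 °C
Reagents that add atoms: hydrogen peroxide, OO
Why: Hydroboration-oxidation, in which the bulky dialkylborane adds anti-Markovnikov to the monosubstituted olefin much faster than to the trisubstituted C6=C7 olefin or to the ketone next to the quaternary C4, and any C10 carbinol from over-reduction is returned to the ketone in step 7.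

Step 7
Reactants: 11 (2R)-2-(3-hydroxypropyl)-2,5-dimethylcyclohept-4-en-1-one
Product: 12 3-[(1R)-1,4-dimethyl-7-oxocyclohept-3-en-1-yl]propanal
Conditions: Dess-Martin periodinane (1.3 equiv), CH2Cl2, 0 °C to rt
Reagents that add atoms: none
Why: Dess-Martin oxidation, a neutral way from the primary alcohol to the aldehyde that leaves the olefin, the ketone and C4 untouched.

Step 8
Reactants: 12 3-[(1R)-1,4-dimethyl-7-oxocyclohept-3-en-1-yl]propanal; 13 isopropyltriphenylphosphonium iodide
Product: 15 (2R)-2,5-dimethyl-2-(4-methylpent-3-en-1-yl)cyclohept-4-en-1-one, via isopropylidenetriphenylphosphorane 14 (not isolated)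
Conditions: 13 (1.3 equiv), n-BuLi (1.25 equiv), THF, 0 °C; then 12, -78 °C to rt
Reagents that add atoms: none
Why: Wittig olefination, in which the unstabilised ylide takes the unhindered aldehyde C1 at low temperature and not the ketone C10 shielded by the quaternary C4, and no olefin geometry is at stake because C11 carries two methyl groups.

Step 9
Reactants: 15 (2R)-2,5-dimethyl-2-(4-methylpent-3-en-1-yl)cyclohept-4-en-1-one
Product: 17 (3R,3aS,8aR)-6,8a-dimethyl-3-(prop-1-en-2-yl)-2,3,4,5,8,8a-hexahydroazulen-3a(1H)-ol (cis-fused hydroazulenol), via chloro(methyl)aluminium alkoxide 16 (not isolated)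
Conditions: Me2AlCl (1.5 equiv, 1 M in hexanes), CH2Cl2, -78 to 0 °C; then cold 1 M HCl
Reagents that add atoms: none
Why: Me2AlCl binds the C10 carbonyl oxygen, the nucleophilic olefin carbon C1 attacks C10 and, within one six-centre transition state (O, C10, C1, C11, CH2, H), a hydrogen of a C11 methyl group passes to oxygen, so that the C1-C10 bond, the C10 hydroxyl and the isopropenyl group arise together; the complexed alcohol then loses methane to give alkoxide 16, which shuts off proton-catalysed follow-up reactions such as addition of the hydroxyl to C6=C7. The closest known reaction type is the alkylaluminium halide-promoted intramolecular carbonyl-ene cyclisation of δ,ε-unsaturated aldehydes and ketones bearing a trisubstituted olefin to 2-isopropenylcycloalkanols. Ring A closes in the five-membered mode, exo with respect to both the C=O and the C=C bond, over the tether C4-C3-C2. C10 is controlled by C4, since the tether reaches the carbonyl carbon only when the C4-C3 bond stands roughly perpendicular to the carbonyl plane, and ring B allows this only with C5 kept close to C9, which gives the cis ring fusion with the oxygen on the face of the C4 methyl group. C1 is controlled by the cyclic hydrogen transfer, which needs a small O-C10-C1-C11 dihedral angle and so places the isopropenyl group cis to the hydroxyl on the new cyclopentane. The step needs the side-chain olefin to react ahead of the equally substituted C6=C7 olefin, and this is secured because either ring-olefin carbon could bond to C10 only by building a four-membered ring.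

Step 10
Reactants: 17 (3R,3aS,8aR)-6,8a-dimethyl-3-(prop-1-en-2-yl)-2,3,4,5,8,8a-hexahydroazulen-3a(1H)-ol
Product: 19 (1S,2R,5R,7S,8S)-5,8-dimethyl-2-(prop-1-en-2-yl)-11-oxatricyclo[6.2.1.0(1,5)]undecan-7-ol, via anti-epoxide 18 (not isolated)
Conditions: m-CPBA (1.05 equiv), CH2Cl2, -10 °C to rt
Reagents that add atoms: 3-chloroperbenzoic acid (m-CPBA), O=C(OO)c1cccc(Cl)c1
Why: Prilezhaev epoxidation followed by acid-catalysed transannular epoxide opening, in which the electron-rich trisubstituted C6=C7 olefin is oxidised before the 1,1-disubstituted isopropenyl group, the peracid comes from the outer face of ring B because C10 and its hydroxyl cover the inner face (the isopropyl analogue of 17 is known to pass into its C7-O-C10 oxide in this way), and the hydroxyl, helped by the liberated 3-chlorobenzoic acid, opens 18 at the tertiary C7 with inversion in a 5-exo mode, which sets C7 and leaves the C6 oxygen trans to the bridge.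

Step 11
Reactants: 19 (1S,2R,5R,7S,8S)-5,8-dimethyl-2-(prop-1-en-2-yl)-11-oxatricyclo[6.2.1.0(1,5)]undecan-7-ol
Product: 20 (1S,2R,5R,7S,8S)-2-(3-hydroxyprop-1-en-2-yl)-5,8-dimethyl-11-oxatricyclo[6.2.1.0(1,5)]undecan-7-ol
Conditions: SeO2 (0.3 equiv), t-BuOOH (2.5 equiv), CH2Cl2, rt
Reagents that add atoms: tert-butyl hydroperoxide, CC(C)(C)OO; selenium dioxide, O=[Se]=O (catalytic oxygen carrier)
Why: Riley-type allylic oxidation with catalytic SeO2 (ene reaction at the terminal CH2, then [2,3]-shift), in which the isopropenyl group is the only olefin left and its methyl hydrogens are far more accessible than the single allylic hydrogen on C1 buried next to the quaternary C10, so that oxygen should end up on C12.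

Step 12
Reactants: 20 (1S,2R,5R,7S,8S)-2-(3-hydroxyprop-1-en-2-yl)-5,8-dimethyl-11-oxatricyclo[6.2.1.0(1,5)]undecan-7-ol
Product: 21 (1S,2R,5R,7S,8S)-2-[(2S)-1-hydroxypropan-2-yl]-5,8-dimethyl-11-oxatricyclo[6.2.1.0(1,5)]undecan-7-ol
Conditions: Ru(OAc)2[(S)-BINAP] (2 mol %), H2 (100 atm), MeOH, rt
Reagents that add atoms: none
Why: Noyori asymmetric hydrogenation of an allylic alcohol, in which the C12 hydroxyl binds divalent ruthenium and the ligand selects the olefin face, the (S)-ligand being chosen by analogy with 2-substituted acrylic acids and 2-substituted prop-2-en-1-ols, where ligand and product descriptors coincide when the oxygenated carbon ranks first and the methyl group last, while high pressure holds back double-bond migration and the diastereomer derived from the minor enantiomer of 9 can be removed from 21 by chromatography or crystallisation.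

Step 13
Reactants: 21 (1S,2R,5R,7S,8S)-2-[(2S)-1-hydroxypropan-2-yl]-5,8-dimethyl-11-oxatricyclo[6.2.1.0(1,5)]undecan-7-ol; 22 4-(benzyloxy)-3-methoxybenzoic acid
Product: 23 (2S)-2-[(1S,2R,5R,7S,8S)-7-hydroxy-5,8-dimethyl-11-oxatricyclo[6.2.1.0(1,5)]undecan-2-yl]propyl 4-(benzyloxy)-3-methoxybenzoate
Conditions: 22 (1.05 equiv), DCC (1.1 equiv), DMAP (0.1 equiv), CH2Cl2, 0 °C to rt
Reagents that add atoms: none
Why: Steglich esterification, in which the primary C12 hydroxyl is acylated much faster than the secondary C6 hydroxyl flanked by the quaternary C7, so that about one equivalent of acid at low temperature makes protection of C6 unnecessary.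

Step 14
Reactants: 23 (2S)-2-[(1S,2R,5R,7S,8S)-7-hydroxy-5,8-dimethyl-11-oxatricyclo[6.2.1.0(1,5)]undecan-2-yl]propyl 4-(benzyloxy)-3-methoxybenzoate
Product: 24 (2S)-2-[(1S,2R,5R,7S,8S)-7-hydroxy-5,8-dimethyl-11-oxatricyclo[6.2.1.0(1,5)]undecan-2-yl]propyl 4-hydroxy-3-methoxybenzoate (target)
Conditions: H2 (1 atm), 10% Pd/C, EtOAc, rt
Reagents that add atoms: none
Why: Hydrogenolysis of the benzyl aryl ether over palladium, at a stage where the molecule holds no olefin or other reducible group and no stereocentre is touched.

**Compound list**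

1 | ethyl 2-acetylpent-4-enoate (ethyl 2-allylacetoacetate, racemic) | CCOC(=O)C(CC=C)C(C)=O | starting material
2 | 3-chloro-2-methylprop-1-ene (methallyl chloride) | C=C(C)CCl | starting material
3 | dilithium dianion of 1 (bis-enolate, from 1 and LiN(i-Pr)2) | [Li+].[Li+].CCOC([O-])=C(CC=C)C([O-])=C | intermediate
4 | ethyl 6-methyl-3-oxo-2-(prop-2-en-1-yl)hept-6-enoate (racemic) | CCOC(=O)C(CC=C)C(=O)CCC(C)=C | intermediate
5 | ethyl 4-methyl-7-oxocyclohept-3-ene-1-carboxylate (racemic) | CCOC(=O)C1CC=C(C)CCC1=O | intermediate
6 | prop-2-en-1-ol (allyl alcohol) | C=CCO | starting material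
7 | prop-2-en-1-yl 4-methyl-7-oxocyclohept-3-ene-1-carboxylate (racemic) | C=CCOC(=O)C1CC=C(C)CCC1=O | intermediate
8 | prop-2-en-1-yl 1,4-dimethyl-7-oxocyclohept-3-ene-1-carboxylate (racemic) | C=CCOC(=O)C1(C)CC=C(C)CCC1=O | intermediate
9 | (2R)-2,5-dimethyl-2-(prop-2-en-1-yl)cyclohept-4-en-1-one (C4 = R) | C=CC[C@]1(C)CC=C(C)CCC1=O | intermediate
10 | 9-{3-[(1R)-1,4-dimethyl-7-oxocyclohept-3-en-1-yl]propyl}-9-borabicyclo[3.3.1]nonane (from 9 and 9-BBN) | C1CC2CCCC(C1)B2CCC[C@]1(C)CC=C(C)CCC1=O | intermediate
11 | (2R)-2-(3-hydroxypropyl)-2,5-dimethylcyclohept-4-en-1-one | OCCC[C@]1(C)CC=C(C)CCC1=O | intermediate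
12 | 3-[(1R)-1,4-dimethyl-7-oxocyclohept-3-en-1-yl]propanal | O=CCC[C@]1(C)CC=C(C)CCC1=O | intermediate
13 | isopropyltriphenylphosphonium iodide | CC(C)[P+](c1ccccc1)(c1ccccc1)c1ccccc1.[I-] | starting material
14 | isopropylidenetriphenylphosphorane | CC(C)=P(c1ccccc1)(c1ccccc1)c1ccccc1 | intermediate
15 | (2R)-2,5-dimethyl-2-(4-methylpent-3-en-1-yl)cyclohept-4-en-1-one (ene precursor) | CC(C)=CCC[C@]1(C)CC=C(C)CCC1=O | intermediate
16 | chloro(methyl)aluminium alkoxide of 17 (from 15 and Me2AlCl) | C=C(C)[C@H]1CC[C@]2(C)CC=C(C)CC[C@]12O[Al](C)Cl | intermediate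
17 | (3R,3aS,8aR)-6,8a-dimethyl-3-(prop-1-en-2-yl)-2,3,4,5,8,8a-hexahydroazulen-3a(1H)-ol (labels 1R,4R,10S; cis ring fusion; hydroxyl, C4 methyl and isopropenyl on one face of ring A) | C=C(C)[C@H]1CC[C@]2(C)CC=C(C)CC[C@]12O | intermediate
18 | (6S,7R)-6,7-epoxide of 17 (oxirane on the ring B face opposite to the C10 hydroxyl) | C=C(C)[C@H]1CC[C@]2(C)C[C@@H]3O[C@]3(C)CC[C@]12O | intermediate
19 | (1S,2R,5R,7S,8S)-5,8-dimethyl-2-(prop-1-en-2-yl)-11-oxatricyclo[6.2.1.0(1,5)]undecan-7-ol (labels 1R,4R,6S,7S,10S) | C=C(C)[C@H]1CC[C@]2(C)C[C@H](O)[C@]3(C)CC[C@]12O3 | intermediate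
20 | (1S,2R,5R,7S,8S)-2-(3-hydroxyprop-1-en-2-yl)-5,8-dimethyl-11-oxatricyclo[6.2.1.0(1,5)]undecan-7-ol | C=C(CO)[C@H]1CC[C@]2(C)C[C@H](O)[C@]3(C)CC[C@]12O3 | intermediate
21 | (1S,2R,5R,7S,8S)-2-[(2S)-1-hydroxypropan-2-yl]-5,8-dimethyl-11-oxatricyclo[6.2.1.0(1,5)]undecan-7-ol (C11 = S) | OC[C@@H](C)[C@H]1CC[C@]2(C)C[C@H](O)[C@]3(C)CC[C@]12O3 | intermediate
22 | 4-(benzyloxy)-3-methoxybenzoic acid (O-benzylvanillic acid) | COc1cc(C(=O)O)ccc1OCc1ccccc1 | starting material
23 | (2S)-2-[(1S,2R,5R,7S,8S)-7-hydroxy-5,8-dimethyl-11-oxatricyclo[6.2.1.0(1,5)]undecan-2-yl]propyl 4-(benzyloxy)-3-methoxybenzoate | COc1cc(C(=O)OC[C@@H](C)[C@H]2CC[C@]3(C)C[C@H](O)[C@]4(C)CC[C@]23O4)ccc1OCc1ccccc1 | intermediate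
24 | (2S)-2-[(1S,2R,5R,7S,8S)-7-hydroxy-5,8-dimethyl-11-oxatricyclo[6.2.1.0(1,5)]undecan-2-yl]propyl 4-hydroxy-3-methoxybenzoate (labels 1R,4R,6S,7S,10S,11S) | COc1cc(C(=O)OC[C@@H](C)[C@H]2CC[C@]3(C)C[C@H](O)[C@]4(C)CC[C@]23O4)ccc1O | target

**Step count**

Total step count: 14. Longest linear sequence: 14 steps (1 to 24); 22 enters as a purchased fragment.

**Steps most likely to fail**

Step 9 (carbonyl-ene closure).
- What may go wrong: the ketone sits next to the quaternary C4 and may stay complexed without being attacked. The equilibrium may lie on the open side. The reaction may also slip from the concerted path into a stepwise cationic one, with chloride capture, hydride shifts and loss of the cis relation between C1 and C10.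
- Fallback: it keeps the C1-C10 bond but uses a stronger carbon nucleophile in a known intramolecular Hosomi-Sakurai allylation. It sets out from 12 and comes back at 17.
- Ethyltriphenylphosphonium bromide is deprotonated with n-BuLi to ethylidenetriphenylphosphorane F1, which is alkylated with (iodomethyl)trimethylsilane to [1-(trimethylsilyl)propan-2-yl]triphenylphosphonium iodide F2.
- A second equivalent of n-BuLi gives [1-(trimethylsilyl)propan-2-ylidene]triphenylphosphorane F3.
- This ylide olefinates 12 to the allylsilane (2R)-2,5-dimethyl-2-[4-methyl-5-(trimethylsilyl)pent-3-en-1-yl]cyclohept-4-en-1-one F4, and both olefin isomers converge on the same product.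
- TiCl4 in CH2Cl2 at -78 °C should then drive attack of C1 on C10 with loss of silicon, giving the isopropenyl carbinol 17 after work-up.

Step 12 (hydrogenation that sets C11).
- What may go wrong: facial discrimination on a 1,1-disubstituted olefin may be weak, and the sense of induction rests on analogy. The ligand may be mismatched with the bias of the tricyclic substituent on C1. Ruthenium hydride may move the double bond towards the enol and so scramble C11.
- Fallback: it gives up both the allylic oxidation and the hydrogenation and forms C12-O and C11-H by catalyst-controlled anti-Markovnikov hydroboration. It sets out from 19 and comes back at 21.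
- CuCl, KOt-Bu and DTBM-SEGPHOS (the antipode being picked by a test on 19) are used with pinacolborane in excess, one equivalent being consumed by the C6 hydroxyl.
- This should add copper hydride across the isopropenyl group to give the C12 pinacol boronate of the tricyclic alcohol F5.
- NaOH/H2O2 oxidises F5 with retention to 21.

Step 11 (allylic oxidation).
- What may go wrong: hydrogen abstraction at the tertiary allylic C1-H instead of the methyl group, over-oxidation of the allylic alcohol to the enal, or sluggish conversion of the hindered olefin.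
- Fallback: it replaces selenium chemistry by an ene-type chlorination and substitution. It sets out from 19 and comes back at 20.
- HOCl generated from Ca(OCl)2 and solid CO2 in CH2Cl2/H2O at 0 °C should add chlorine to the terminal CH2 and lose a methyl proton, giving the allylic chloride (1S,2R,5R,7S,8S)-2-(3-chloroprop-1-en-2-yl)-5,8-dimethyl-11-oxatricyclo[6.2.1.0(1,5)]undecan-7-ol F6.
- KOAc in DMF displaces chloride to give the allylic acetate F7.
- Catalytic K2CO3 in MeOH then frees 20.

**Further compounds**

F1 | step 9 | ethylidenetriphenylphosphorane | CC=P(c1ccccc1)(c1ccccc1)c1ccccc1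
F2 | step 9 | [1-(trimethylsilyl)propan-2-yl]triphenylphosphonium iodide | C[Si](C)(C)CC(C)[P+](c1ccccc1)(c1ccccc1)c1ccccc1.[I-]
F3 | step 9 | [1-(trimethylsilyl)propan-2-ylidene]triphenylphosphorane | C[Si](C)(C)CC(C)=P(c1ccccc1)(c1ccccc1)c1ccccc1
F4 | step 9 | (2R)-2,5-dimethyl-2-[4-methyl-5-(trimethylsilyl)pent-3-en-1-yl]cyclohept-4-en-1-one (E/Z mixture) | C[Si](C)(C)CC(C)=CCC[C@]1(C)CC=C(C)CCC1=O
F5 | step 12 | C12 pinacol boronate of the tricyclic alcohol (C11 arranged as in 21, C6 hydroxyl shown free) | CC1(C)OB(C[C@@H](C)[C@H]2CC[C@]3(C)C[C@H](O)[C@]4(C)CC[C@]23O4)OC1(C)C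
F6 | step 11 | (1S,2R,5R,7S,8S)-2-(3-chloroprop-1-en-2-yl)-5,8-dimethyl-11-oxatricyclo[6.2.1.0(1,5)]undecan-7-ol | C=C(CCl)[C@H]1CC[C@]2(C)C[C@H](O)[C@]3(C)CC[C@]12O3
F7 | step 11 | 2-[(1S,2R,5R,7S,8S)-7-hydroxy-5,8-dimethyl-11-oxatricyclo[6.2.1.0(1,5)]undecan-2-yl]prop-2-en-1-yl acetate | C=C(COC(C)=O)[C@H]1CC[C@]2(C)C[C@H](O)[C@]3(C)CC[C@]12O3
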